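**Retrosynthetic overview**
1. Late decoration of a plain isoflavan leads back to (3R)-2'-hydroxy-5,7,4'-trimethoxyisoflavan: the 7-OH comes from chelation-controlled O-demethylation beside the 8-CHO, the 3'-prenyl from an aromatic Claisen shift from O2', and the 8-CHO from Vilsmeier–Haack formylation.
2. That isoflavan comes from a cis-pterocarpan by hydrogenolysis of a C4–O2' bond that the target does not contain. Ring C of the pterocarpan comes from an O1–C8a aryl etherification of a bromo alcohol.
3. Key disconnection C3–C4: a cis-2-aryl-2,3-dihydrobenzofuran-3-carboxylate is opened to an aryldiazoacetate in which ring A, with C4, sits on O2' as a benzyl ether. The forward step is an enantioselective rhodium-carbene 1,5 C–H insertion, a net O-to-C transposition of the benzyl group.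
4. Enabling feature: the free 2'-OH of ring B is ortho to C1', the carbon that bears C3, so O2', C2', C1', C3 and C4 can form a five-membered ring. C4 is benzylic to ring A with 5-OMe ortho and 7-OMe para, which makes its C–H bonds hydridic and later makes its C–O bond hydrogenolysable.
5. Ring order: temporary dihydrofuran ring (step 4), ring C (step 6), dihydrofuran ring opened again (step 7). Rings A and B are bought.

Key step: step 4

Remark: isoflavan numbering is used for all intermediates (O1, C2, C3, C4, C4a to C8a for rings C and A; C1' to C6' for ring B; O2' is the oxygen on C2').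
Assumption: by analogy with simpler 2-(benzyloxy)aryl diazoacetates the S-configured catalyst is taken to give the (2R,3S) insertion product; should the sense be opposite, Rh2(R-PTTL)4 is used and nothing else changes.

**Step 1**
Reactants: 1 2-bromo-4,6-dimethoxybenzaldehyde
Product: 2 (2-bromo-4,6-dimethoxyphenyl)methanol
Conditions: NaBH4, MeOH–THF, 0 °C
Reagents that add atoms: none
Why: Borohydride reduction of the aryl aldehyde gives the benzylic alcohol whose carbon is the future C4, and neither the aryl bromide nor the methyl ethers are touched.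

**Step 2**
Reactants: 2 (2-bromo-4,6-dimethoxyphenyl)methanol; 3 2-iodo-5-methoxyphenol
Product: 4 1-bromo-2-[(2-iodo-5-methoxyphenoxy)methyl]-3,5-dimethoxybenzene
Conditions: PPh3, DIAD, THF, 0 °C to rt
Reagents that add atoms: none
Why: Mitsunobu etherification joins the acidic ortho-iodophenol through oxygen to the primary benzylic alcohol under neutral conditions, which installs the temporary O2'–C4 tether without passing through a labile electron-rich benzyl halide.

**Step 3**
Reactants: 4 1-bromo-2-[(2-iodo-5-methoxyphenoxy)methyl]-3,5-dimethoxybenzene; 5 ethyl diazoacetate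
Product: 6 ethyl 2-{2-[(2-bromo-4,6-dimethoxyphenyl)methoxy]-4-methoxyphenyl}-2-diazoacetate
Conditions: Pd(PPh3)4 (cat.), Et3N, n-Bu4NBr, MeCN, rt
Reagents that add atoms: none
Why: Palladium-catalysed cross-coupling of an aryl iodide with the C–H bond of a diazoacetate (oxidative addition to zerovalent palladium, base-assisted capture of the diazo carbon, reductive elimination with the diazo group kept) runs at room temperature, where the electron-rich aryl bromide does not add to palladium.

**Step 4**
Reactants: 6 ethyl 2-{2-[(2-bromo-4,6-dimethoxyphenyl)methoxy]-4-methoxyphenyl}-2-diazoacetate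
Product: 7 ethyl (2R,3S)-2-(2-bromo-4,6-dimethoxyphenyl)-6-methoxy-2,3-dihydro-1-benzofuran-3-carboxylate (cis)
Conditions: Rh2(S-PTTL)4 = dirhodium tetrakis[N-phthaloyl-(S)-tert-leucinate] (1 mol %), toluene, −60 °C, slow addition of 6
Reagents that add atoms: none
Why: Rh2(S-PTTL)4 expels N2 from 6 to give a catalyst-bound donor/acceptor carbene at C3, which inserts into one C4–H bond of the O2'–CH2 tether through a concerted, asynchronous, hydride-transfer-like three-centre transition state and so forms C3–C4. The closest known reaction type is the enantioselective intramolecular C–H insertion of 2-(benzyloxy)aryl diazoacetates to cis-2-aryl-2,3-dihydrobenzofuran-3-carboxylates under dirhodium carboxylates derived from N-phthaloyl amino acids. One ring is closed, the temporary five-membered dihydrofuran ring O2'–C2'–C1'–C3–C4, in the 1,5-insertion mode through a five-membered cyclic transition state. C3 is set by the carbene face that the chiral carboxylate pocket leaves open and C4 by which of the two enantiotopic hydrogens is taken, the cis relation coming from the transition state that turns ring A away from the catalyst wall; C4 is only a relay that makes ring C closable and is deleted in step 7, whereas C3 is the stereocentre of the target. The step needs site selectivity over methoxy C–H bonds, over attack on the two electron-rich arenes and over carbene dimerisation: only the tether CH2 stands in a 1,5 relation to C3, its C–H bonds are made hydridic by O2' and by the ortho 5-OMe and para 7-OMe of ring A, and low temperature with slow addition keeps the diazo concentration low. In one operation two bought arenes joined by a simple ether become the complete C6–C3–C6 isoflavan carbon skeleton with its stereocentre, and the oxygen that carried ring A is already the 2'-oxygen of the target.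

**Step 5**
Reactants: 7 ethyl (2R,3S)-2-(2-bromo-4,6-dimethoxyphenyl)-6-methoxy-2,3-dihydro-1-benzofuran-3-carboxylate
Product: 8 [(2R,3R)-2-(2-bromo-4,6-dimethoxyphenyl)-6-methoxy-2,3-dihydro-1-benzofuran-3-yl]methanol (cis; the descriptor at C3 changes by priority only)
Conditions: i-Bu2AlH, CH2Cl2, −78 to 0 °C; aqueous work-up
Reagents that add atoms: none
Why: Non-basic hydride reduction of the ester to the primary alcohol (C2) at low temperature avoids enolisation at the epimerisable C3 and leaves the aryl bromide intact.

**Step 6**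
Reactants: 8 [(2R,3R)-2-(2-bromo-4,6-dimethoxyphenyl)-6-methoxy-2,3-dihydro-1-benzofuran-3-yl]methanol
Product: 9 (6aR,11aR)-1,3,9-trimethoxy-6a,11a-dihydro-6H-[1]benzofuro[3,2-c]chromene (cis-pterocarpan)
Conditions: Pd(OAc)2 (cat.), 2-(di-tert-butylphosphino)-1,1'-binaphthyl (cat.), Cs2CO3, toluene, 70 °C
Reagents that add atoms: none
Why: Intramolecular Buchwald–Hartwig C–O coupling closes the six-membered ring C (O1–C8a bond) because CH2OH and ring A are cis on the dihydrofuran ring, the bulky electron-rich phosphine favouring C–O reductive elimination from divalent palladium over beta-hydride elimination, and no stereocentre is touched.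

**Step 7**
Reactants: 9 (6aR,11aR)-1,3,9-trimethoxy-6a,11a-dihydro-6H-[1]benzofuro[3,2-c]chromene
Product: 10 2-[(3R)-5,7-dimethoxy-3,4-dihydro-2H-chromen-3-yl]-5-methoxyphenol
Conditions: H2 (1 atm), Pd/C, EtOH–EtOAc, rt
Reagents that add atoms: none
Why: Hydrogenolysis of the activated benzylic C4–O2' bond, the classical cleavage of pterocarpans to 2'-hydroxyisoflavans, removes the tether, turns the relay stereocentre C4 into CH2 and frees the 2'-OH, while C3 takes no part and stays R.

**Step 8**
Reactants: 10 2-[(3R)-5,7-dimethoxy-3,4-dihydro-2H-chromen-3-yl]-5-methoxyphenol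
Product: 12 (3R)-3-(2-hydroxy-4-methoxyphenyl)-5,7-dimethoxy-3,4-dihydro-2H-chromene-8-carbaldehyde, via iminium salt 11 (not isolated)
Conditions: POCl3, DMF, 0 °C to rt; then H2O
Reagents that add atoms: N,N-dimethylformamide CN(C)C=O; water O
Why: Vilsmeier–Haack formylation should prefer the phloroglucinol-type ring A (three oxygen donors) to the resorcinol-type ring B, and C8 to C6, because C8 is flanked by the tied-back ring oxygen O1 whereas C6 is shielded by the 5-OMe methyl group that the C4 methylene pushes towards it, as is known for 5,7-dialkoxyflavans.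

**Step 9**
Reactants: 13 2-methylbut-3-en-2-ol
Product: 14 tert-butyl 2-methylbut-3-en-2-yl carbonate
Conditions: n-BuLi, THF, 0 °C; then Boc2O, 0 °C to rt
Reagents that add atoms: di-tert-butyl dicarbonate CC(C)(C)OC(=O)OC(=O)OC(C)(C)C
Why: O-acylation of the lithium tertiary alkoxide with the dicarbonate gives the mixed carbonate that serves as the 1,1-dimethylallyl donor.

**Step 10**
Reactants: 12 (3R)-3-(2-hydroxy-4-methoxyphenyl)-5,7-dimethoxy-3,4-dihydro-2H-chromene-8-carbaldehyde; 14 tert-butyl 2-methylbut-3-en-2-yl carbonate
Product: 15 (3R)-5,7-dimethoxy-3-{4-methoxy-2-[(2-methylbut-3-en-2-yl)oxy]phenyl}-3,4-dihydro-2H-chromene-8-carbaldehyde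
Conditions: Pd(PPh3)4 (cat.), THF, 0 °C
Reagents that add atoms: none
Why: In this Tsuji–Trost O-allylation, ionisation by zerovalent palladium with loss of CO2 gives the 1,1-dimethyl-pi-allyl complex and tert-butoxide, which deprotonates the only free phenol, and kinetic attack of the phenoxide at the more substituted terminus at low temperature gives the tertiary ether.

**Step 11**
Reactants: 15 (3R)-5,7-dimethoxy-3-{4-methoxy-2-[(2-methylbut-3-en-2-yl)oxy]phenyl}-3,4-dihydro-2H-chromene-8-carbaldehyde
Product: 17 (3R)-3-[2-hydroxy-4-methoxy-3-(3-methylbut-2-en-1-yl)phenyl]-5,7-dimethoxy-3,4-dihydro-2H-chromene-8-carbaldehyde, via ortho-dienone 16 (not isolated)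
Conditions: toluene, sealed tube, 120 °C
Reagents that add atoms: none
Why: In the aromatic Claisen rearrangement the [3,3] shift goes to C3', the only free ortho position, and inverts the allyl unit so that the 1,1-dimethylallyl ether becomes the prenyl group, after which tautomerisation of the dienone restores the 2'-OH.

**Step 12**
Reactants: 17 (3R)-3-[2-hydroxy-4-methoxy-3-(3-methylbut-2-en-1-yl)phenyl]-5,7-dimethoxy-3,4-dihydro-2H-chromene-8-carbaldehyde
Product: 18 (3R)-7-hydroxy-3-[2-hydroxy-4-methoxy-3-(3-methylbut-2-en-1-yl)phenyl]-5-methoxy-3,4-dihydro-2H-chromene-8-carbaldehyde (target)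
Conditions: MgI2, THF, reflux; then H2O
Reagents that add atoms: none
Why: In this chelation-controlled ether cleavage magnesium binds the formyl oxygen and the neighbouring 7-OMe oxygen and iodide removes the methyl group by SN2 attack, a mild method known to spare a prenyl group next to a free phenol, while 5-OMe and 4'-OMe have no neighbouring carbonyl and C2 is a hindered beta-branched site.

**Compound list**
1 | 2-bromo-4,6-dimethoxybenzaldehyde | COc1cc(Br)c(C=O)c(OC)c1 | starting material
2 | (2-bromo-4,6-dimethoxyphenyl)methanol | COc1cc(Br)c(CO)c(OC)c1 | intermediate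
3 | 2-iodo-5-methoxyphenol | COc1ccc(I)c(O)c1 | starting material
4 | 1-bromo-2-[(2-iodo-5-methoxyphenoxy)methyl]-3,5-dimethoxybenzene | COc1cc(Br)c(COc2cc(OC)ccc2I)c(OC)c1 | intermediate
5 | ethyl diazoacetate | CCOC(=O)C=[N+]=[N-] | starting material
6 | ethyl 2-{2-[(2-bromo-4,6-dimethoxyphenyl)methoxy]-4-methoxyphenyl}-2-diazoacetate | CCOC(=O)C(=[N+]=[N-])c1ccc(OC)cc1OCc1c(Br)cc(OC)cc1OC | intermediate
7 | ethyl (2R,3S)-2-(2-bromo-4,6-dimethoxyphenyl)-6-methoxy-2,3-dihydro-1-benzofuran-3-carboxylate | CCOC(=O)[C@H]1c2ccc(OC)cc2O[C@H]1c3c(Br)cc(OC)cc3OC | intermediate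
8 | [(2R,3R)-2-(2-bromo-4,6-dimethoxyphenyl)-6-methoxy-2,3-dihydro-1-benzofuran-3-yl]methanol | OC[C@H]1c2ccc(OC)cc2O[C@H]1c3c(Br)cc(OC)cc3OC | intermediate
9 | (6aR,11aR)-1,3,9-trimethoxy-6a,11a-dihydro-6H-[1]benzofuro[3,2-c]chromene | COc1ccc2c(c1)O[C@H]1c3c(OC)cc(OC)cc3OC[C@@H]21 | intermediate
10 | 2-[(3R)-5,7-dimethoxy-3,4-dihydro-2H-chromen-3-yl]-5-methoxyphenol | COc1ccc([C@@H]2COc3cc(OC)cc(OC)c3C2)c(O)c1 | intermediate
11 | {[(3R)-3-(2-hydroxy-4-methoxyphenyl)-5,7-dimethoxy-3,4-dihydro-2H-chromen-8-yl]methylidene}dimethylammonium dichlorophosphate | COc1ccc([C@@H]2COc3c(C=[N+](C)C)c(OC)cc(OC)c3C2)c(O)c1.[O-]P(=O)(Cl)Cl | intermediate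
12 | (3R)-3-(2-hydroxy-4-methoxyphenyl)-5,7-dimethoxy-3,4-dihydro-2H-chromene-8-carbaldehyde | COc1ccc([C@@H]2COc3c(C=O)c(OC)cc(OC)c3C2)c(O)c1 | intermediate
13 | 2-methylbut-3-en-2-ol | C=CC(C)(C)O | starting material
14 | tert-butyl 2-methylbut-3-en-2-yl carbonate | C=CC(C)(C)OC(=O)OC(C)(C)C | intermediate
15 | (3R)-5,7-dimethoxy-3-{4-methoxy-2-[(2-methylbut-3-en-2-yl)oxy]phenyl}-3,4-dihydro-2H-chromene-8-carbaldehyde | COc1ccc([C@@H]2COc3c(C=O)c(OC)cc(OC)c3C2)c(OC(C)(C)C=C)c1 | intermediate
16 | (3R)-5,7-dimethoxy-3-[4-methoxy-5-(3-methylbut-2-en-1-yl)-6-oxocyclohexa-1,3-dien-1-yl]-3,4-dihydro-2H-chromene-8-carbaldehyde (transient ring carbon undefined) | COC1=CC=C([C@@H]2COc3c(C=O)c(OC)cc(OC)c3C2)C(=O)C1CC=C(C)C | intermediate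
17 | (3R)-3-[2-hydroxy-4-methoxy-3-(3-methylbut-2-en-1-yl)phenyl]-5,7-dimethoxy-3,4-dihydro-2H-chromene-8-carbaldehyde | COc1ccc([C@@H]2COc3c(C=O)c(OC)cc(OC)c3C2)c(O)c1CC=C(C)C | intermediate
18 | (3R)-7-hydroxy-3-[2-hydroxy-4-methoxy-3-(3-methylbut-2-en-1-yl)phenyl]-5-methoxy-3,4-dihydro-2H-chromene-8-carbaldehyde | COc1ccc([C@@H]2COc3c(C=O)c(O)cc(OC)c3C2)c(O)c1CC=C(C)C | target

Total step count: 12
Longest linear sequence: 11 steps (1 to 18 through steps 1 to 8 and 10 to 12; step 9 is a side branch)

**Steps most likely to fail**

**Step 4.**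
- Risk: poor facial selectivity at the carbene carbon, or erosion of the cis preference, because the tether CH2 is flanked by two ortho substituents of ring A.
- Fallback: stereocontrol passes from the catalyst to a covalent resolving group. It sets out from 8 of insufficient enantiomeric purity and comes back at 8. Steglich esterification (DCC, DMAP, CH2Cl2) with (2S)-2-methoxy-2-phenylacetic acid gives diastereomeric esters. The wanted one, the O-methylmandelate of (2R,3R)-8 F1, is separated by chromatography or crystallisation. Saponification (LiOH, THF–H2O) returns 8, and the insertion then only has to deliver the ring closure.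

**Step 8.**
- Risk: poor positional selectivity, with attack at C6 or on ring B beside attack at C8.
- Fallback: direct formylation is replaced by halogenation and metalation. It sets out from 10 and comes back at 12.
  - The phenol is silylated (TBSCl, imidazole, DMF) to the silyl ether F2.
  - NBS (one equivalent, CH2Cl2, −78 °C) follows the C8 bromination known for 5,7-dialkoxyflavans and gives the 8-bromide F3, which can be purified as a single isomer.
  - Bromine–lithium exchange (n-BuLi, THF, −78 °C) and a DMF quench give the silylated 8-carbaldehyde F4.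
  - TBAF in THF frees the phenol to give 12.

**Step 3.**
- Risk: slow oxidative addition of the hindered, electron-rich aryl iodide, so that palladium-induced decomposition of the diazo ester takes over.
- Fallback: the diazo group is introduced after the C–C bond. It sets out from 4 and comes back at 6. Negishi-type coupling of the C–I bond with the Reformatsky reagent BrZnCH2CO2Et (Pd(PPh3)4, THF–DMPU) gives the ethyl arylacetate F5. Regitz diazo transfer (4-acetamidobenzenesulfonyl azide, DBU, MeCN) then gives 6.

**Further compounds**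
F1 | step 4 | [(2R,3R)-2-(2-bromo-4,6-dimethoxyphenyl)-6-methoxy-2,3-dihydro-1-benzofuran-3-yl]methyl (2S)-2-methoxy-2-phenylacetate | CO[C@H](C(=O)OC[C@H]1c2ccc(OC)cc2O[C@H]1c3c(Br)cc(OC)cc3OC)c4ccccc4
F2 | step 8 | tert-butyl{2-[(3R)-5,7-dimethoxy-3,4-dihydro-2H-chromen-3-yl]-5-methoxyphenoxy}dimethylsilane | COc1ccc([C@@H]2COc3cc(OC)cc(OC)c3C2)c(O[Si](C)(C)C(C)(C)C)c1
F3 | step 8 | {2-[(3R)-8-bromo-5,7-dimethoxy-3,4-dihydro-2H-chromen-3-yl]-5-methoxyphenoxy}(tert-butyl)dimethylsilane | COc1ccc([C@@H]2COc3c(Br)c(OC)cc(OC)c3C2)c(O[Si](C)(C)C(C)(C)C)c1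
F4 | step 8 | (3R)-3-{2-[(tert-butyldimethylsilyl)oxy]-4-methoxyphenyl}-5,7-dimethoxy-3,4-dihydro-2H-chromene-8-carbaldehyde | COc1ccc([C@@H]2COc3c(C=O)c(OC)cc(OC)c3C2)c(O[Si](C)(C)C(C)(C)C)c1
F5 | step 3 | ethyl 2-{2-[(2-bromo-4,6-dimethoxyphenyl)methoxy]-4-methoxyphenyl}acetate | CCOC(=O)Cc1ccc(OC)cc1OCc1c(Br)cc(OC)cc1OC
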